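(All runs are calculated for an exercise, noise included.)

- The constants are hidden, so you count turnovers instead: how much Q each Z makes per minute.

| setting | violet | amber | grey | teal | ochre |
|---|---|---|---|---|---|
| E | 0.400 M | 0.240 M | 0.400 M | 0.400 M | 0.200 M |
| J | 1.20 M | 1.04 M | 2.40 M | 1.20 M | 2.40 M |
| Z | 8.00 × 10⁻⁴ M | 8.00 × 10⁻⁴ M | 8.00 × 10⁻⁴ M | 0.00240 M | 8.00 × 10⁻⁴ M |
| time |  |  |  |  | 25 min |

| run | time / min | [Q] / M |
|---|---|---|
| violet run | 1.0 | 0.0143 |
| violet run | 2.2 | 0.0361 |
| violet run | 5.0 | 0.0752 |
| violet run | 11 | 0.1601 |
| violet run | 25 | 0.3015 |
| amber run | 1.0 | 0.0110 |
| amber run | 2.2 | 0.0297 |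
| amber run | 5.0 | 0.0579 |
| amber run | 11 | 0.1175 |
| amber run | 25 | 0.2103 |
| grey run | 1.0 | 0.0245 |
| grey run | 2.2 | 0.0497 |
| grey run | 5.0 | 0.1052 |
| grey run | 11 | 0.2113 |
| grey run | 25 | 0.3540 |
| teal run | 1.0 | 0.0345 |
| teal run | 2.2 | 0.0706 |
| teal run | 5.0 | 0.1592 |
| teal run | 11 | 0.3094 |
| teal run | 25 | 0.3994 |

(readings scatter by 0.002 M)

* the power of [J] that the first rate follows, about the charge of the violet run; measure it at two percent of E made into Q
* the power of [Z] that the first rate follows, about the charge of the violet run; measure it at two percent of E made into Q
* the amber run starts with 0.160 M less of E and of J than the violet run, and with no Q. Compared where both hold the same amount of E, once fifteen percent of what the amber run was charged with has turned into Q, is the amber run faster, slower or alike (within a tenth)?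
* Q in the ochre run at 25 min, as a share of the E charged

- Overall: E + J -> Q, with Z as catalyst.
- Constant volume, constant temperature.
- Readings of a species count what is bound in complexes too.
- An order is taken over about fifteen percent of the charge, up and down.

- Take the readings at 5.0 min, where the scatter is 2.66% of the violet Q. This is later than the asked two percent, so what follows is an estimate.
- Teal holds 3.00 times the Z of violet and has 2.12 times its Q. The mean order in Z over that span is therefore 0.683.
- Suppose that some Q forms without Z, by a background reaction. The order in Z then climbs with Z, so at the violet charge it lies below that mean. Under that supposition, this mean is your upper bound.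
- Grey holds 2.00 times the J of violet and has 1.40 times its Q, a mean order in J of 0.484. The same picture puts the order in J at the violet charge below that mean.
- Suppose also that the cycle ignores J and the background ignores Z. The two orders then add up to 1, which gives a lower bound of 0.516 for Z.
- To tighten the bracket, divide the extra Q of teal by its extra Z and by the time. This is the mean turnover frequency up to 5.0 min, the Q made per Z per minute, 10.5 /min.
- In violet, that frequency accounts for 0.0420 M of the 0.0752 M read at 5.0 min. The cycle's share is 0.559. I commit to this as the order in Z, and to the remaining 0.441 as the order in J.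
- Ochre has the Z of violet. Over 25 min, the same frequency gives 0.210 M, which is more than the 0.200 M of E charged. That count is rough: ochre is charged with less E than violet, and the background comes on top. I commit to just under 100%.
- The forecast reads the runs as “a catalyst-limited cycle that is partly saturated in E” and gives 0.57 for J, 0.74 for Z, alike for amber and 95% for ochre, which puts both orders above my upper bounds.
- The flask gives 0.46 for J and 0.55 for Z, and the Z order lies inside the bracket. Amber is alike, with a rate ratio of 1.0, and ochre reaches 97.1%.

    Z + E → ZE (268.2 /M/min)
    ZE + J → Rx (654.0 /M/min)
    Rx → Q + Z (25.86 /min)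
    E + J → Q (0.01566 /M/min)
    Z + E ⇌ ZE', settled at all times (10.30 /M)

- The step from E + J to Q splits the orders. About the violet charge without that step, the order in Z is 1.0 and the order in J is 0.015. Take the same step away from ochre and Q falls from 97.1% to 84.2%. That lower Q is a mean turnover frequency of 8.42 /min over 25 min, below the 10.5 /min counted from teal and violet.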